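- The vessel, stirred at −20 °C, held 0.1 mol% of free catalyst on its starting material, and by 50.0 min the summer run read 12.7 % target with 84.8 % starting material still present.

| setting | summer | dawn | flask |
|---|---|---|---|
| starting material | 0.050 M | 0.034 M | 0.050 M |
| second substrate | 0.50 equiv | 0.50 equiv | 0.500 equiv |
| reagent | 0.70 equiv | 0.70 equiv | 0.700 equiv |
| free catalyst | 0.1 mol% | 0.1 mol% | 0.1 mol% |
| temperature | −20 °C | −25 °C | −20 °C |
| remark | the very flask that is asked about, followed so far | run made earlier |  |
| time |  |  | 50 min |

| run | time / min | target / % | starting material / % |
|---|---|---|---|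
| summer | 6.00 | 9.7 | 89.3 |
| summer | 20.0 | 12.3 | 86.4 |
| summer | 30.0 | 12.3 | 86.3 |
| summer | 50.0 | 12.7 | 84.8 |
| dawn | 4.00 | 7.2 | 92.6 |
| dawn | 8.00 | 10.0 | 89.3 |
| dawn | 12.0 | 11.6 | 88.4 |
| dawn | 20.0 | 13.0 | 86.9 |

(readings scatter by 0.5 percentage points)

- percent here means starting material units held: one self-condensation product counts as two
- target taken out counts as made
- the analysis behind the earlier runs scatters by 0.5 percentage points, standard deviation
- steps thought possible: starting material + free catalyst <-> catalyst intermediate A; reagent + catalyst intermediate A -> free catalyst + target; second substrate + free catalyst <-> catalyst intermediate B; reagent + catalyst intermediate B -> free catalyst + second product; 2 starting material -> self-condensation product; second substrate <-> dormant form; free catalyst -> spent catalyst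
- additions bring no volume worth counting

- Monday's: change nothing and wait 1.5 h more
- Friday's: at 50 min add free catalyst, 100 % of the amount charged, then wait 1.5 h
- Saturday's: at 50 min take out 90 % of the target then present, then wait 1.5 h
- Tuesday's: at 50 min raise the temperature by 10 K, then wait 1.5 h
- Thursday's: at 50 min add reagent, 50.0 % of the amount charged, then wait 1.5 h

* target, in percent of the starting material first charged, at 50 min
* what to do for the largest gain in target; "none" if nothing gains more than 2 percentage points (Monday's / Friday's / Saturday's / Tuesday's / Thursday's / none)
* target present, with what was taken out counted in, in percent of the starting material first charged, after Friday's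
* target present, with what was taken out counted in, in percent of the starting material first charged, after Saturday's

- I followed one catalyst molecule: each time it stood free, it either went round again or fell to spent catalyst.
- The summer readings from 20.0 min on averaged 12.4 %, so I read 124 as the target made per catalyst charged before it fell, the turnover number, which put its chance of falling per target at 0.806 %.
- I turned the question round: for reagent to stop the summer flask, with second substrate taking its full charge in reagent, this number had to reach 200, but it stood lower.
- For an option without new catalyst to gain 2 percentage points in the summer flask at this same turnover number, 16.1 % of the catalyst charge had to be working at 50 min.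
- Taking the 6.00 min reading as a first-order approach to the plateau, I read a loss of 0.252 min⁻¹, which by that estimate left <0.001 % working, far below that need.
- So I committed to about 12.4 % now and to Friday's, whose second charge at the same turnover number gave 24.9 %; Saturday's stayed at the plateau.
- The forecast gave 12.5 % (12.1 % to 12.9 %), Friday's, 22 % (19.5 % to 25 %) after Friday's and 12.6 % (12.1 % to 13.2 %) after Saturday's: “Only fresh catalyst restarts the reaction.” Its Friday figure stood below mine.
- The flask gave 12.0 % at 50 min, with spent catalyst at 100 % of the catalyst charged. Friday's added 8.9 points, reaching 20.9 %, so the second charge made 89.4 targets per catalyst, against 120 for the first. For the forecast's "now" to be wrong, this flask had to differ in its charge: at 0.055 mol% or 0.15 mol% of free catalyst, the computed answer had moved by 5 points from that of this flask.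

    starting material + free catalyst ⇌ catalyst intermediate A (K = 51.0 M⁻¹, k = 5900 M⁻¹ min⁻¹, Ea = 40.0 kJ mol⁻¹, ΔH = −83.0 kJ mol⁻¹)
    reagent + catalyst intermediate A → free catalyst + target (k = 2700 M⁻¹ min⁻¹, Ea = 40.0 kJ mol⁻¹)
    second substrate + free catalyst ⇌ catalyst intermediate B (K = 15.0 M⁻¹, k = 6200 M⁻¹ min⁻¹, Ea = 39.0 kJ mol⁻¹, ΔH = −33.0 kJ mol⁻¹)
    reagent + catalyst intermediate B → free catalyst + second product (k = 9900 M⁻¹ min⁻¹, Ea = 42.0 kJ mol⁻¹)
    2 starting material → self-condensation product (k = 0.00750 M⁻¹ min⁻¹, Ea = 55.0 kJ mol⁻¹)
    second substrate ⇌ dormant form (K = 2.80, k = 0.290 min⁻¹, Ea = 78.0 kJ mol⁻¹, ΔH = 25.0 kJ mol⁻¹)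
    free catalyst → spent catalyst (k = 0.960 min⁻¹, Ea = 68.0 kJ mol⁻¹)
    (constants at −20 °C)

- For the neighbour flask with 0.25 mol% of free catalyst, the turnover number gave 31.1 %. That neighbour flask computed to 24.6 %, less than the turnover number gave, with 52 % of its reagent left.

Readings and results stem from a simulated flask on assumed constants.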